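**Assumptions.** (1) Methyl (S)-leucate, the methyl ester of L-leucic acid, is bought. (2) The target's 2,3-trans-3,4-trans (all-equatorial) chroman is the thermodynamic diastereomer, so only C4 has to be set by the chiral starting material.

## Retrosynthetic overview
1. Sideroxylonal C (11) comes from Vilsmeier tetra-formylation of the chroman pentol 10, done last.
2. Pentol 10 comes from Lewis-acid ionisation, ortho-O attack and demethylation of the diaryl carbinol 9, which closes the pyran ring (C2–O). C2 and C3 equilibrate to the all-equatorial isomer under control of C4.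
3. Carbinol 9 comes from aryl ketone 8, which forms in one pot from diazoketone 7 by photochemical Wolff rearrangement (new C3–C4 bond, C4 retained) and aryllithium capture of the ketene (ring B on C2).
4. Diazoketone 7 comes from ketone 6 and Weinreb amide 5, which come from inversion Friedel–Crafts arylation (ring A on C4) of the triflate of methyl L-leucate, the only chiral source.

Rings are built in this order: aryl ring A on C4, then the C3–C4 bond and aryl ring B on C2, then pyran closure, then the four formyl groups.

## Route

**Step 1**
Reactants: 1, methyl (S)-2-hydroxy-4-methylpentanoate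
Product: 2, methyl (S)-4-methyl-2-(triflyloxy)pentanoate
Conditions: Tf2O, 2,6-lutidine, CH2Cl2, −78 → 0 °C
Reagents that add atoms: triflic anhydride, O=S(=O)(C(F)(F)F)OS(=O)(=O)C(F)(F)F (adds SO2CF3)
Why: Alcohol triflation converts the hydroxyl into a leaving group with no change at the stereocentre.

**Step 2**
Reactants: 2; 3, 1,3,5-trimethoxybenzene
Product: 4, methyl (S)-4-methyl-2-(2,4,6-trimethoxyphenyl)pentanoate
Conditions: 3 (3 equiv), 2,6-di-tert-butylpyridine, CH2Cl2, 0 → 25 °C
Reagents that add atoms: none (3 is the reactant)
Why: This is an Effenberger-type SN2 Friedel–Crafts alkylation of the very nucleophilic arene with the α-triflyloxy ester; Walden inversion sets C4 of the target (the CIP label stays S because the aryl group ranks below the ester carbon). The symmetric arene avoids regiochemical issues.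

**Step 3**
Reactants: 4
Product: 5, (S)-N-methoxy-N,4-dimethyl-2-(2,4,6-trimethoxyphenyl)pentanamide
Conditions: MeNHOMe·HCl, i-PrMgCl (3 equiv), THF, −20 → 0 °C
Reagents that add atoms: N,O-dimethylhydroxylamine, CNOC (adds N(Me)OMe)
Why: Grignard-mediated aminolysis (Williams Weinreb amide synthesis); the cold, hindered, electron-rich aryl acetate does not epimerise.

**Step 4**
Reactants: 5
Product: 6, (5S)-2,7-dimethyl-5-(2,4,6-trimethoxyphenyl)octan-4-one
Conditions: i-BuMgBr (3 equiv), THF, 0 °C
Reagents that add atoms: isobutylmagnesium bromide, CC(C)C[Mg]Br (adds i-Bu; its CH2CH(CH3)2 becomes C3 plus the isopropyl group)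
Why: Weinreb ketone synthesis stops at the ketone through the chelated tetrahedral intermediate, and C4 is untouched.

**Step 5**
Reactants: 6
Product: 7, (5S)-3-diazo-2,7-dimethyl-5-(2,4,6-trimethoxyphenyl)octan-4-one
Conditions: (a) LiHMDS, CF3CO2CH2CF3, THF, −78 °C; (b) MsN3, Et3N, H2O, MeCN, 25 °C
Reagents that add atoms: methanesulfonyl azide, CS(=O)(=O)N=[N+]=[N-] (adds N2); the trifluoroacetyl group from CF3CO2CH2CF3 is transient and lost
Why: Danheiser detrifluoroacetylative diazo transfer occurs at the less hindered CH2 (kinetic enolate), giving the α-diazoketone with C4 untouched.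

**Step 6**
Reactants: 7
Product: 8, (2R,3R)-2-isopropyl-5-methyl-1,3-bis(2,4,6-trimethoxyphenyl)hexan-1-one
Conditions: hν (350 nm), THF, −20 °C; then 2,4,6-(MeO)3C6H2Li, −78 → 0 °C; then AcOH quench
Reagents that add atoms: 2,4,6-trimethoxyphenyllithium, COc1cc(OC)c([Li])c(OC)c1 (made from 3 and n-BuLi; adds ring B); AcOH, CC(=O)O (adds H only)
Why: Proposed new method: photolysis triggers a concerted Wolff 1,2-shift of the stereogenic, di-ortho-oxygenated benzylic carbon C4, which migrates with retention onto the isopropyl-bearing carbene carbon. This forms the C3–C4 bond and a persistent hindered dialkylketene, which the aryllithium intercepts to give the lithium enolate and, after protonation, ketone 8 (ring B on C2). C4 is retained, C3 is set kinetically by protonation and re-equilibrates in step 8. The closest known reactions are Arndt–Eistert/Wolff homologation and ketene + organolithium addition; the new element is applying the photo-Wolff/ketene-arylation sequence to a stereogenic hindered benzylic migrating group.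

**Step 7**
Reactants: 8
Product: 9, (2R,3R)-2-isopropyl-5-methyl-1,3-bis(2,4,6-trimethoxyphenyl)hexan-1-ol (carbinol carbon as an epimeric mixture)
Conditions: LiAlH4, THF, 0 °C
Reagents that add atoms: none (hydride adds H only)
Why: Ketone reduction gives a carbinol whose new stereocentre is irrelevant because it is ionised in step 8.

**Step 8**
Reactants: 9
Product: 10, (2R,3R,4R)-4-isobutyl-3-isopropyl-2-(2,4,6-trihydroxyphenyl)chromane-5,7-diol
Conditions: BBr3 (9 equiv), CH2Cl2, −78 → 25 °C; then H2O
Reagents that add atoms: none (aqueous work-up only restores O–H)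
Why: BBr3 ionises the benzylic carbinol to a cation stabilised by the trioxygenated ring B, the ortho oxygen of ring A closes the pyran (cyclodemethylation, flavan-type cyclisation), and BBr3 then cleaves the remaining aryl methyl ethers. Ionisation and alkene formation are reversible, so C2 and C3 settle in the all-equatorial 2,3-trans-3,4-trans arrangement relative to C4, which has no leaving group and is not scrambled. Minor diastereomers are removed chromatographically.

**Step 9**
Reactants: 10
Product: 11, sideroxylonal C
Conditions: POCl3, DMF, 0 → 50 °C; then aq. NaOAc, 60 °C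
Reagents that add atoms: DMF, CN(C)C=O (supplies the four formyl carbons); water, O (supplies the formyl oxygens)
Why: Vilsmeier–Haack formylation of the four free, strongly activated positions flanked by hydroxyl groups (C6 and C8 of ring A, C3′ and C5′ of ring B) installs the two aldehydes on each ring; stereocentres are untouched.

## Compound list
1 | methyl (S)-2-hydroxy-4-methylpentanoate | CC(C)C[C@H](O)C(=O)OC | starting material
2 | methyl (S)-4-methyl-2-(trifluoromethanesulfonyloxy)pentanoate | CC(C)C[C@H](OS(=O)(=O)C(F)(F)F)C(=O)OC | intermediate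
3 | 1,3,5-trimethoxybenzene | COc1cc(OC)cc(OC)c1 | starting material
4 | methyl (S)-4-methyl-2-(2,4,6-trimethoxyphenyl)pentanoate | CC(C)C[C@@H](c1c(OC)cc(OC)cc1OC)C(=O)OC | intermediate
5 | (S)-N-methoxy-N,4-dimethyl-2-(2,4,6-trimethoxyphenyl)pentanamide | CC(C)C[C@@H](c1c(OC)cc(OC)cc1OC)C(=O)N(C)OC | intermediate
6 | (5S)-2,7-dimethyl-5-(2,4,6-trimethoxyphenyl)octan-4-one | CC(C)CC(=O)[C@@H](CC(C)C)c1c(OC)cc(OC)cc1OC | intermediate
7 | (5S)-3-diazo-2,7-dimethyl-5-(2,4,6-trimethoxyphenyl)octan-4-one | CC(C)C(=[N+]=[N-])C(=O)[C@@H](CC(C)C)c1c(OC)cc(OC)cc1OC | intermediate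
8 | (2R,3R)-2-isopropyl-5-methyl-1,3-bis(2,4,6-trimethoxyphenyl)hexan-1-one | CC(C)C[C@@H](c1c(OC)cc(OC)cc1OC)[C@@H](C(C)C)C(=O)c1c(OC)cc(OC)cc1OC | intermediate
9 | (2R,3R)-2-isopropyl-5-methyl-1,3-bis(2,4,6-trimethoxyphenyl)hexan-1-ol (carbinol carbon unspecified) | CC(C)C[C@@H](c1c(OC)cc(OC)cc1OC)[C@@H](C(C)C)C(O)c1c(OC)cc(OC)cc1OC | intermediate
10 | (2R,3R,4R)-4-isobutyl-3-isopropyl-2-(2,4,6-trihydroxyphenyl)chromane-5,7-diol | CC(C)C[C@H]1c2c(O)cc(O)cc2O[C@@H](c2c(O)cc(O)cc2O)[C@@H]1C(C)C | intermediate
11 | sideroxylonal C | CC(C)C[C@H]1c2c(O)c(C=O)c(O)c(C=O)c2O[C@@H](c2c(O)c(C=O)c(O)c(C=O)c2O)[C@@H]1C(C)C | target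

## Summary
Total steps: 9. Longest linear sequence: 9.

Three steps most likely to fail:
1. **Step 6 (new photo-Wolff/ketene arylation).** The carbene may undergo a 1,2-H shift from the isopropyl group to give an enone, and the hindered ketene may couple poorly with the aryllithium. Fallback (known chemistry): from ketone 6, Wittig methoxymethylenation (Ph3P=CHOMe) and hydrolysis give the α-branched aldehyde, and 2,4,6-trimethoxyphenyllithium addition gives carbinol 9, rejoining at step 7.
2. **Step 5 (diazo transfer).** Enolisation at the α-aryl C4–H could epimerise C4 or give the wrong regiochemistry. Fallback: hydrolyse ester 4 (KOSiMe3), convert to the acid chloride ((COCl)2), and acylate 1-diazo-2-methylpropane (from isobutyraldehyde hydrazone and MnO2) to give 7 directly.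
3. **Step 9 (tetra-formylation).** The acid-labile benzylic aryl ether and the electron-rich polyphenol may decompose or under-formylate. Fallback: hydroxymethylate the four free positions with aqueous HCHO under mild base, then oxidise the CH2OH groups to CHO with IBX or MnO2.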